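## Retrosynthetic overview

- The strategy rests on C2 of pyranone ring C: it is a bare OCH2 between O1 and the stereogenic C3, so it is carried as the ortho O–CH3 group of ring A and bonded to C3 last, by C–H insertion of a carbene placed at C3.
- Target 20 ⇐ (fluoride, then acid) protected (R)-isoflavanone 18 ⇐ (C2–C3 bond, ring C, C3 stereocentre) α-diazo deoxybenzoin 16 ⇐ (diazo transfer) deoxybenzoin 15.
- 15 ⇐ (C4–C4a bond) ring A aryllithium 14 + ring B arylacetic Weinreb amide 11.
- 11 ⇐ one-carbon homologation of aldehyde 6 ⇐ Stille prenylation of bromide 4 ⇐ ketalisation and bromination of 2,3-dihydroxy-4-methoxybenzaldehyde 1.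
- Ring order: rings A and B are bought as benzenes; ring C is the only ring formed, in step 10.

Key step: step 10

Remark on the chemistry: Rh2(S-PTTL)4 is dirhodium tetrakis[N-phthaloyl-(S)-tert-leucinate]. Its sense of induction in this insertion cannot be predicted with confidence. The route is written with it for the (R) product; the mirror-image catalyst Rh2(R-PTTL)4 serves equally if the sense proves opposite.

## Route

Step 1
Reactants: 1 2,3-dihydroxy-4-methoxybenzaldehyde; 2 dichlorodiphenylmethane
Product: 3 7-methoxy-2,2-diphenyl-1,3-benzodioxole-4-carbaldehyde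
Conditions: Ph2CCl2 (1.5 equiv), Ph2O, 175 °C
Reagents that add atoms: none
Why: Double O-alkylation of the catechol by the benzylic gem-dichloride (ketalisation through the chlorodiphenylmethyl cation) with loss of two HCl should give the diphenylmethylene ketal, whose ketal carbon carries no hydrogen and so offers the later carbene no C–H bond.

Step 2
Reactants: 3 7-methoxy-2,2-diphenyl-1,3-benzodioxole-4-carbaldehyde
Product: 4 6-bromo-7-methoxy-2,2-diphenyl-1,3-benzodioxole-4-carbaldehyde
Conditions: NBS (1.05 equiv), MeCN, 0 °C → rt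
Reagents that add atoms: N-bromosuccinimide, O=C1CCC(=O)N1Br
Why: Electrophilic aromatic bromination should occur at C6 alone, because C6 is ortho to the methoxy group, para to the ketal oxygen on C3a and meta to the formyl group, whereas C5 lies ortho to the formyl group.

Step 3
Reactants: 4 6-bromo-7-methoxy-2,2-diphenyl-1,3-benzodioxole-4-carbaldehyde; 5 tributyl(3-methylbut-2-enyl)stannane
Product: 6 7-methoxy-6-(3-methylbut-2-enyl)-2,2-diphenyl-1,3-benzodioxole-4-carbaldehyde
Conditions: Pd(PPh3)4 (5 mol %), DMF, 100 °C; aq. KF work-up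
Reagents that add atoms: none
Why: Stille cross-coupling (oxidative addition of zerovalent palladium into the C–Br bond, transmetalation of the allylic stannane, reductive elimination) should replace bromine by the linear prenyl group while aldehyde and ketal stay untouched.

Step 4
Reactants: 6 7-methoxy-6-(3-methylbut-2-enyl)-2,2-diphenyl-1,3-benzodioxole-4-carbaldehyde
Product: 8 2-[7-methoxy-6-(3-methylbut-2-enyl)-2,2-diphenyl-1,3-benzodioxol-4-yl]acetonitrile, via N-(1-tosylalkenyl)formamide 7 (not isolated)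
Conditions: TosMIC, t-BuOK, DME, −40 °C; then MeOH, reflux
Reagents that add atoms: tosylmethyl isocyanide (TosMIC), Cc1ccc(cc1)S(=O)(=O)C[N+]#[C-]
Why: In this van Leusen reductive cyanation the TosMIC anion condenses with the aldehyde to formamide 7, which methoxide deformylates so that loss of sulfinate leaves the one-carbon-homologated nitrile under purely basic conditions that ketal and prenyl group tolerate.

Step 5
Reactants: 8 2-[7-methoxy-6-(3-methylbut-2-enyl)-2,2-diphenyl-1,3-benzodioxol-4-yl]acetonitrile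
Product: 9 2-[7-methoxy-6-(3-methylbut-2-enyl)-2,2-diphenyl-1,3-benzodioxol-4-yl]acetic acid
Conditions: KOH, EtOH/H2O (2:1), reflux; then cold 1 M HCl to pH 3
Reagents that add atoms: potassium hydroxide, [K+].[OH-]; water, O
Why: Alkaline nitrile hydrolysis should give the arylacetic acid, since ketal, aryl ethers and the isolated alkene are inert to hydroxide and the short cold acidification is too mild to open the ketal.

Step 6
Reactants: 9 2-[7-methoxy-6-(3-methylbut-2-enyl)-2,2-diphenyl-1,3-benzodioxol-4-yl]acetic acid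
Product: 11 N-methoxy-N-methyl-2-[7-methoxy-6-(3-methylbut-2-enyl)-2,2-diphenyl-1,3-benzodioxol-4-yl]acetamide, via acyl imidazole 10 (not isolated)
Conditions: CDI, THF, rt; then MeNHOMe·HCl, rt
Reagents that add atoms: N,O-dimethylhydroxylamine hydrochloride, CNOC.Cl
Why: Activation of the acid as acyl imidazole 10 and aminolysis by N,O-dimethylhydroxylamine (Weinreb amide formation) is near-neutral, spares the ketal and gives an acyl donor that stops at the ketone stage in step 8.

Step 7
Reactants: 12 4-bromo-3-methoxyphenol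
Product: 13 (4-bromo-3-methoxyphenoxy)triisopropylsilane
Conditions: TIPSCl, imidazole, DMF, rt
Reagents that add atoms: chlorotriisopropylsilane, CC(C)[Si](Cl)(C(C)C)C(C)C
Why: Standard phenol silylation gives the bulky triisopropylsilyl ether, chosen because it should survive n-BuLi, DBU and the rhodium carbene and still be cleaved by fluoride at the end.

Step 8
Reactants: 13 (4-bromo-3-methoxyphenoxy)triisopropylsilane; 11 N-methoxy-N-methyl-2-[7-methoxy-6-(3-methylbut-2-enyl)-2,2-diphenyl-1,3-benzodioxol-4-yl]acetamide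
Product: 15 1-[2-methoxy-4-(triisopropylsilyloxy)phenyl]-2-[7-methoxy-6-(3-methylbut-2-enyl)-2,2-diphenyl-1,3-benzodioxol-4-yl]ethanone, via aryllithium 14 (not isolated)
Conditions: 13, n-BuLi, THF, −78 °C; then 11, −78 → 0 °C; aq. NH4Cl
Reagents that add atoms: none
Why: Bromine–lithium exchange gives aryllithium 14 (silyl ether para, so no silyl migration), which adds once to the Weinreb amide (Weinreb ketone synthesis), over-addition being excluded and enolisation of the arylacetamide limited by the low temperature.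

Step 9
Reactants: 15 1-[2-methoxy-4-(triisopropylsilyloxy)phenyl]-2-[7-methoxy-6-(3-methylbut-2-enyl)-2,2-diphenyl-1,3-benzodioxol-4-yl]ethanone
Product: 16 2-diazo-1-[2-methoxy-4-(triisopropylsilyloxy)phenyl]-2-[7-methoxy-6-(3-methylbut-2-enyl)-2,2-diphenyl-1,3-benzodioxol-4-yl]ethanone
Conditions: p-ABSA, DBU, MeCN, 0 °C → rt
Reagents that add atoms: 4-acetamidobenzenesulfonyl azide (p-ABSA), CC(=O)Nc1ccc(cc1)S(=O)(=O)N=[N+]=[N-]
Why: Regitz diazo transfer should work directly because the methylene group is activated by both the ketone and the aryl ring, as in deoxybenzoin itself, and DBU is too weak a nucleophile to cleave the triisopropylsilyl ether.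

Step 10
Reactants: 16 2-diazo-1-[2-methoxy-4-(triisopropylsilyloxy)phenyl]-2-[7-methoxy-6-(3-methylbut-2-enyl)-2,2-diphenyl-1,3-benzodioxol-4-yl]ethanone
Product: 18 (3R)-3-[7-methoxy-6-(3-methylbut-2-enyl)-2,2-diphenyl-1,3-benzodioxol-4-yl]-7-(triisopropylsilyloxy)chroman-4-one, via rhodium carbene 17 (not isolated)
Conditions: Rh2(S-PTTL)4 (1 mol %), 4 Å MS, CH2Cl2 (0.01 M), −20 °C → rt
Reagents that add atoms: none
Why: Proposed new method: the dirhodium catalyst expels N2 from the aryl/acyl (donor/acceptor) diazoketone to give electrophilic rhodium carbene 17 at the future C3, and a C–H bond of the ortho O–CH3 group, made hydridic by the adjacent oxygen lone pair, is inserted in a concerted three-centre, hydride-transfer-like transition state, so that the C2–C3 and C3–H bonds form together and the catalyst is released. The closest known reactions are dirhodium-carboxylate-catalysed insertions of ortho-alkoxyaryl α-diazoketones into O–CH2R bonds giving chroman-4-ones and enantioselective intermolecular insertions of aryl/acceptor carbenes into methyl ether C–H bonds; what is untested is the union of a primary O–CH3 bond and a diaryl diazoketone in one enantioselective ring closure. Ring C closes by C2–C3 bond formation through a six-membered cyclic array of C3, C4, C4a, C8a, O1 and the methyl carbon (a 1,6-insertion), the five-membered alternative being absent because that position is the ether oxygen itself. C3 is the only new stereocentre and is set under catalyst control, the phthalimido/tert-butyl pocket of the tert-leucinate ligands leaving one face of the carbene carbon open to the C–H bond. The step needs chemoselectivity for C–H insertion over oxonium ylide formation at the same methoxy oxygen, over cyclopropanation and over other C–H or arene sites: the ylide can revert because its [1,2]-methyl shift is slow, the prenyl alkene is meta on ring B and cannot reach C3 (high dilution holds back the bimolecular reaction), the ketal carbon bears no hydrogen and its phenyl rings could only be reached through a seven-membered ring. Site selectivity follows from there being a single O–CH3 group within reach, the ring B methoxy group lying para to the carbene-bearing carbon.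

Step 11
Reactants: 18 (3R)-3-[7-methoxy-6-(3-methylbut-2-enyl)-2,2-diphenyl-1,3-benzodioxol-4-yl]-7-(triisopropylsilyloxy)chroman-4-one
Product: 19 (3R)-7-hydroxy-3-[7-methoxy-6-(3-methylbut-2-enyl)-2,2-diphenyl-1,3-benzodioxol-4-yl]chroman-4-one
Conditions: HF·pyridine, pyridine, THF, 0 °C → rt
Reagents that add atoms: none
Why: Fluoride-driven cleavage of the aryl silyl ether, made easier by the para carbonyl group, under buffered non-basic conditions should free the 7-hydroxyl without enolising the C3 stereocentre or touching the ketal.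

Step 12
Reactants: 19 (3R)-7-hydroxy-3-[7-methoxy-6-(3-methylbut-2-enyl)-2,2-diphenyl-1,3-benzodioxol-4-yl]chroman-4-one
Product: 20 (3R)-3-[2,3-dihydroxy-4-methoxy-5-(3-methylbut-2-enyl)phenyl]-7-hydroxychroman-4-one
Conditions: TFA/CH2Cl2 (1:4), H2O (5 equiv), 0 °C
Reagents that add atoms: none
Why: Acid-catalysed ketal hydrolysis through the diphenyl-stabilised oxocarbenium ion, trapped by water as benzophenone, should free the catechol, while low temperature and short contact are meant to spare the prenyl alkene (no free hydroxyl is ortho to it) and the C3 stereocentre.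

## Compound list

1 | 2,3-dihydroxy-4-methoxybenzaldehyde | COc1ccc(C=O)c(O)c1O | starting material
2 | dichlorodiphenylmethane | ClC(Cl)(c1ccccc1)c1ccccc1 | starting material
3 | 7-methoxy-2,2-diphenyl-1,3-benzodioxole-4-carbaldehyde | COc1ccc(C=O)c2OC(c3ccccc3)(c3ccccc3)Oc12 | intermediate
4 | 6-bromo-7-methoxy-2,2-diphenyl-1,3-benzodioxole-4-carbaldehyde | COc1c(Br)cc(C=O)c2OC(c3ccccc3)(c3ccccc3)Oc12 | intermediate
5 | tributyl(3-methylbut-2-enyl)stannane | CCCC[Sn](CCCC)(CCCC)CC=C(C)C | starting material
6 | 7-methoxy-6-(3-methylbut-2-enyl)-2,2-diphenyl-1,3-benzodioxole-4-carbaldehyde | COc1c(CC=C(C)C)cc(C=O)c2OC(c3ccccc3)(c3ccccc3)Oc12 | intermediate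
7 | N-[2-(7-methoxy-6-prenyl-2,2-diphenyl-1,3-benzodioxol-4-yl)-1-tosylvinyl]formamide (alkene geometry undefined; not isolated) | O=CNC(=Cc1cc(CC=C(C)C)c(OC)c2OC(c3ccccc3)(c3ccccc3)Oc12)S(=O)(=O)c1ccc(C)cc1 | intermediate
8 | 2-[7-methoxy-6-(3-methylbut-2-enyl)-2,2-diphenyl-1,3-benzodioxol-4-yl]acetonitrile | COc1c(CC=C(C)C)cc(CC#N)c2OC(c3ccccc3)(c3ccccc3)Oc12 | intermediate
9 | 2-[7-methoxy-6-(3-methylbut-2-enyl)-2,2-diphenyl-1,3-benzodioxol-4-yl]acetic acid | COc1c(CC=C(C)C)cc(CC(=O)O)c2OC(c3ccccc3)(c3ccccc3)Oc12 | intermediate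
10 | 1-(imidazol-1-yl)-2-[7-methoxy-6-prenyl-2,2-diphenyl-1,3-benzodioxol-4-yl]ethanone, the acyl imidazole (not isolated) | COc1c(CC=C(C)C)cc(CC(=O)n3ccnc3)c2OC(c3ccccc3)(c3ccccc3)Oc12 | intermediate
11 | N-methoxy-N-methyl-2-[7-methoxy-6-(3-methylbut-2-enyl)-2,2-diphenyl-1,3-benzodioxol-4-yl]acetamide | COc1c(CC=C(C)C)cc(CC(=O)N(C)OC)c2OC(c3ccccc3)(c3ccccc3)Oc12 | intermediate
12 | 4-bromo-3-methoxyphenol | COc1cc(O)ccc1Br | starting material
13 | (4-bromo-3-methoxyphenoxy)triisopropylsilane | COc1cc(O[Si](C(C)C)(C(C)C)C(C)C)ccc1Br | intermediate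
14 | 2-methoxy-4-(triisopropylsilyloxy)phenyllithium (not isolated) | [Li]c1ccc(O[Si](C(C)C)(C(C)C)C(C)C)cc1OC | intermediate
15 | 1-[2-methoxy-4-(triisopropylsilyloxy)phenyl]-2-[7-methoxy-6-(3-methylbut-2-enyl)-2,2-diphenyl-1,3-benzodioxol-4-yl]ethanone | COc1cc(O[Si](C(C)C)(C(C)C)C(C)C)ccc1C(=O)Cc1cc(CC=C(C)C)c(OC)c2OC(c3ccccc3)(c3ccccc3)Oc12 | intermediate
16 | 2-diazo-1-[2-methoxy-4-(triisopropylsilyloxy)phenyl]-2-[7-methoxy-6-(3-methylbut-2-enyl)-2,2-diphenyl-1,3-benzodioxol-4-yl]ethanone | COc1cc(O[Si](C(C)C)(C(C)C)C(C)C)ccc1C(=O)C(=[N+]=[N-])c1cc(CC=C(C)C)c(OC)c2OC(c3ccccc3)(c3ccccc3)Oc12 | intermediate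
17 | rhodium carbene formed from 16 (carboxylate ligands and second rhodium atom omitted; not isolated) | COc1cc(O[Si](C(C)C)(C(C)C)C(C)C)ccc1C(=O)C(=[Rh])c1cc(CC=C(C)C)c(OC)c2OC(c3ccccc3)(c3ccccc3)Oc12 | intermediate
18 | (3R)-3-[7-methoxy-6-(3-methylbut-2-enyl)-2,2-diphenyl-1,3-benzodioxol-4-yl]-7-(triisopropylsilyloxy)chroman-4-one | COc1c(CC=C(C)C)cc([C@@H]2COc3cc(O[Si](C(C)C)(C(C)C)C(C)C)ccc3C2=O)c2OC(c3ccccc3)(c3ccccc3)Oc12 | intermediate
19 | (3R)-7-hydroxy-3-[7-methoxy-6-(3-methylbut-2-enyl)-2,2-diphenyl-1,3-benzodioxol-4-yl]chroman-4-one | COc1c(CC=C(C)C)cc([C@@H]2COc3cc(O)ccc3C2=O)c2OC(c3ccccc3)(c3ccccc3)Oc12 | intermediate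
20 | (3R)-3-[2,3-dihydroxy-4-methoxy-5-(3-methylbut-2-enyl)phenyl]-7-hydroxychroman-4-one | COc1c(CC=C(C)C)cc([C@@H]2COc3cc(O)ccc3C2=O)c(O)c1O | target

## Step count and risks

Total step count: 12. Longest linear sequence: 11 steps (steps 1–6 and 8–12, from 1); the ring A branch is step 7.

Steps most likely to fail:

1. Step 10 (carbene C–H insertion). The carbene may be diverted into oxonium ylide formation followed by methyl migration, may dimerise, or may insert with low facial selectivity. The fallback uses known reaction types only, sets out from Weinreb amide 11 and returns at 18.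
 - 4-Bromoresorcinol is silylated at the hydroxyl remote from bromine (TIPSCl, imidazole, CH2Cl2, 0 °C) to give 2-bromo-5-(triisopropylsilyloxy)phenol F1.
 - F1 is capped with MOMCl/i-Pr2NEt as [4-bromo-3-(methoxymethoxy)phenoxy]triisopropylsilane F2.
 - Bromine–lithium exchange (n-BuLi, THF, −78 °C) gives 2-(methoxymethoxy)-4-(triisopropylsilyloxy)phenyllithium F3, which is added to 11 to give the 2-(methoxymethoxy) deoxybenzoin F4.
 - PPTS in methanol at 50 °C removes the MOM group ortho to the ketone and should give the 2-hydroxy deoxybenzoin F5.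
 - N,N-Dimethylformamide dimethyl acetal (toluene, 90 °C) supplies C2 and closes ring C as the 7-silyloxy isoflavone F6.
 - Asymmetric transfer hydrogenation (RuCl(p-cymene)[(R,R)-TsDPEN], HCO2H/Et3N, EtOAc, 40 °C) reduces the C2–C3 double bond and then the ketone with dynamic kinetic resolution at C3. This should give the cis-(3R,4R)-isoflavan-4-ol F7; the (S,S) catalyst is taken if the sense is opposite.
 - Dess–Martin periodinane with NaHCO3 in CH2Cl2 at 0 °C reoxidises C4 without touching C3 and gives 18.

2. Step 12 (ketal hydrolysis). Acid may hydrate the prenyl alkene, and acid-catalysed enolisation at C3 may erode enantiopurity while the robust ketal is being opened. The fallback sets out from deoxybenzoin 15 and returns at 20.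
 - The ketal is removed before any stereocentre exists (AcOH/H2O 4:1, 80 °C) to give the catechol deoxybenzoin F8.
 - F8 is silylated (TBSCl, imidazole, DMF) to the 2',3'-bis(tert-butyldimethylsilyl) deoxybenzoin F9.
 - Diazo transfer as in step 9 gives the tris-silyl diazoketone F10.
 - Rh2(S-PTTL)4 as in step 10 should give, through the tris-silyl rhodium carbene F11, the tris-silyl (R)-isoflavanone F12.
 - HF·pyridine in pyridine/THF then removes all three silyl groups in one buffered fluoride step and gives 20, so that no strong acid meets the prenyl group or C3.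

3. Step 3 (Stille prenylation). Allylic transposition during transmetalation may deliver the branched 1,1-dimethylallyl isomer, and oxidative addition at the hindered, electron-rich bromide may be slow. The fallback sets out from bromide 4 and returns at 6.
 - Stille coupling with allyltributylstannane (Pd(PPh3)4, DMF, 90 °C), where no allylic regiochemistry is at stake, gives the 6-allyl aldehyde F13.
 - Cross-metathesis with excess 2-methyl-2-butene (second-generation Grubbs catalyst, CH2Cl2, 40 °C) converts the allyl group into the prenyl group and gives 6.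

## Further compounds

F1 | step 10 | 2-bromo-5-(triisopropylsilyloxy)phenol | Oc1cc(O[Si](C(C)C)(C(C)C)C(C)C)ccc1Br
F2 | step 10 | [4-bromo-3-(methoxymethoxy)phenoxy]triisopropylsilane | COCOc1cc(O[Si](C(C)C)(C(C)C)C(C)C)ccc1Br
F3 | step 10 | 2-(methoxymethoxy)-4-(triisopropylsilyloxy)phenyllithium | [Li]c1ccc(O[Si](C(C)C)(C(C)C)C(C)C)cc1OCOC
F4 | step 10 | 2-(methoxymethoxy) deoxybenzoin | COCOc1cc(O[Si](C(C)C)(C(C)C)C(C)C)ccc1C(=O)Cc1cc(CC=C(C)C)c(OC)c2OC(c3ccccc3)(c3ccccc3)Oc12
F5 | step 10 | 2-hydroxy deoxybenzoin | Oc1cc(O[Si](C(C)C)(C(C)C)C(C)C)ccc1C(=O)Cc1cc(CC=C(C)C)c(OC)c2OC(c3ccccc3)(c3ccccc3)Oc12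
F6 | step 10 | 7-silyloxy isoflavone | COc1c(CC=C(C)C)cc(-c2coc3cc(O[Si](C(C)C)(C(C)C)C(C)C)ccc3c2=O)c2OC(c3ccccc3)(c3ccccc3)Oc12
F7 | step 10 | cis-(3R,4R)-isoflavan-4-ol | COc1c(CC=C(C)C)cc([C@@H]2COc3cc(O[Si](C(C)C)(C(C)C)C(C)C)ccc3[C@@H]2O)c2OC(c3ccccc3)(c3ccccc3)Oc12
F8 | step 12 | catechol deoxybenzoin | COc1cc(O[Si](C(C)C)(C(C)C)C(C)C)ccc1C(=O)Cc1cc(CC=C(C)C)c(OC)c(O)c1O
F9 | step 12 | 2',3'-bis(tert-butyldimethylsilyl) deoxybenzoin | COc1cc(O[Si](C(C)C)(C(C)C)C(C)C)ccc1C(=O)Cc1cc(CC=C(C)C)c(OC)c(O[Si](C)(C)C(C)(C)C)c1O[Si](C)(C)C(C)(C)C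
F10 | step 12 | tris-silyl diazoketone | COc1cc(O[Si](C(C)C)(C(C)C)C(C)C)ccc1C(=O)C(=[N+]=[N-])c1cc(CC=C(C)C)c(OC)c(O[Si](C)(C)C(C)(C)C)c1O[Si](C)(C)C(C)(C)C
F11 | step 12 | tris-silyl rhodium carbene (ligands omitted) | COc1cc(O[Si](C(C)C)(C(C)C)C(C)C)ccc1C(=O)C(=[Rh])c1cc(CC=C(C)C)c(OC)c(O[Si](C)(C)C(C)(C)C)c1O[Si](C)(C)C(C)(C)C
F12 | step 12 | tris-silyl (R)-isoflavanone | COc1c(CC=C(C)C)cc([C@@H]2COc3cc(O[Si](C(C)C)(C(C)C)C(C)C)ccc3C2=O)c(O[Si](C)(C)C(C)(C)C)c1O[Si](C)(C)C(C)(C)C
F13 | step 3 | 6-allyl aldehyde, 6-allyl-7-methoxy-2,2-diphenyl-1,3-benzodioxole-4-carbaldehyde | COc1c(CC=C)cc(C=O)c2OC(c3ccccc3)(c3ccccc3)Oc12
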